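**Retrosynthetic overview**
Feature: number the tetrahydrofuran O1, C2 (3,4-dimethoxyphenyl, ring A), C3 and C4 (methyls), C5 (syringyl, ring B). The two methoxy groups of ring A are adjacent, para and meta to C2, so ring A maps onto a C2-ethynyl group (two carbons) plus the symmetric 2,3-dimethoxybuta-1,3-diene (four carbons).
Endgame: target ⇐ debenzylation ⇐ DDQ aromatisation ⇐ cobalt-catalysed (4+2) of the 2-ethynyl tetrahydrofuran with the diene.
Ethynyl tetrahydrofuran ⇐ desilylation ⇐ ionic reduction of the hemiketal formed from a syringyl-lithium and a 5-alkynyl-3,4-dimethyl-γ-lactone (sets C5 trans to C4).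
Lactone ⇐ α-methylation (sets C4) ⇐ oxidative lactonisation ⇐ hydroboration ⇐ syn-crotylboration of a silylpropynal (sets the cis C2/C3 pair).
Ring order: ring B is bought, the oxygen ring is closed next (as the lactone), and ring A is built last.

Key step: step 10

Remark: hydride addition to a 3,4-trans-dimethyl five-membered oxocarbenium ion is assumed to follow the inside-attack envelope model, which places the substituent on the cationic carbon trans to the neighbouring methyl. The cis C2/C3 relationship is therefore fixed by crotylboration, and only the trans C4/C5 relationship is left to the reduction.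

Target numbering (O1, C2 to C5 as above) is used for all tetrahydrofurans. The target is (2R,3S,4S,5S): 2,3-cis, 3,4-trans, 4,5-trans.

**Step 1**
Reactants: 1 (triisopropylsilyl)acetylene
Product: 3 3-(triisopropylsilyl)prop-2-ynal, via lithium (triisopropylsilyl)acetylide 2 (not isolated)
Conditions: n-BuLi, THF, −78 °C; DMF, −78 to 0 °C; cold 1 M HCl
Reagents that add atoms: N,N-dimethylformamide CN(C)C=O
Why: Formylation of a lithium acetylide with DMF is the standard route to silyl ynals, and the acidic quench collapses the hemiaminal alkoxide before dimethylamine can add in conjugate fashion.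

**Step 2**
Reactants: 3 3-(triisopropylsilyl)prop-2-ynal; 4 (Z)-but-2-ene; 5 (+)-B-methoxydiisopinocampheylborane (from (−)-α-pinene)
Product: 9 (3R,4S)-4-methyl-1-(triisopropylsilyl)hex-5-en-1-yn-3-ol, via (Z)-crotylpotassium 6 (not isolated), via (Z)-crotyldiisopinocampheylborane 7 (not isolated), via homoallylic diisopinocampheylborinate 8 (not isolated)
Conditions: 4, KOtBu, n-BuLi, THF, −78 to −45 °C; 5, −78 °C; BF3·OEt2; 3, −78 °C; then NaOH, H2O2, 0 °C to rt
Reagents that add atoms: none
Why: In this Brown asymmetric crotylboration the closed chair transition state turns the Z geometry of 7 into the syn hydroxyl/methyl relationship, and the isopinocampheyl groups derived from (−)-α-pinene select the aldehyde face that gives (3R,4S), which become C2 (R) and C3 (S) of the target.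

**Step 3**
Reactants: 9 (3R,4S)-4-methyl-1-(triisopropylsilyl)hex-5-en-1-yn-3-ol
Product: 11 (3S,4R)-3-methyl-6-(triisopropylsilyl)hex-5-yne-1,4-diol, via bis(9-borabicyclononyl) adduct 10 (not isolated)
Conditions: 9-BBN (2.5 equiv), THF, 0 °C to rt; then NaOH, H2O2, 0 °C
Reagents that add atoms: hydrogen peroxide OO
Why: In this chemoselective hydroboration–oxidation 9-BBN adds anti-Markovnikov to the unhindered monosubstituted alkene much faster than to the alkyne shielded by the triisopropylsilyl group, and no stereocentre is touched.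

**Step 4**
Reactants: 11 (3S,4R)-3-methyl-6-(triisopropylsilyl)hex-5-yne-1,4-diol
Product: 13 (4S,5R)-4-methyl-5-[(triisopropylsilyl)ethynyl]dihydrofuran-2(3H)-one (methyl/alkynyl cis), via lactol 12 (not isolated)
Conditions: TEMPO (0.2 equiv), PhI(OAc)2 (2.5 equiv), CH2Cl2, rt
Reagents that add atoms: none
Why: In this TEMPO/PhI(OAc)2 oxidative lactonisation the oxoammonium salt oxidises the primary alcohol first, the hydroxy aldehyde closes to lactol 12, and 12 is oxidised again, so the propargylic carbinol oxygen becomes the ring oxygen with its configuration retained.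

**Step 5**
Reactants: 13 (4S,5R)-4-methyl-5-[(triisopropylsilyl)ethynyl]dihydrofuran-2(3H)-one
Product: 15 (3S,4S,5R)-3,4-dimethyl-5-[(triisopropylsilyl)ethynyl]dihydrofuran-2(3H)-one (3,4-trans/4,5-cis), via lithium enolate 14 (not isolated)
Conditions: LiN(SiMe3)2, THF, −78 °C; MeI, −78 to −40 °C
Reagents that add atoms: iodomethane CI
Why: In this diastereoselective lactone enolate alkylation MeI approaches the planar enolate from the face opposite the neighbouring methyl and the alkynyl group, which share one face, so the new methyl (target C4, S) ends trans to the C3 methyl.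

**Step 6**
Reactants: 16 4-bromo-2,6-dimethoxyphenol
Product: 17 2-(benzyloxy)-5-bromo-1,3-dimethoxybenzene
Conditions: BnBr, K2CO3, DMF, rt to 50 °C
Reagents that add atoms: benzyl bromide BrCc1ccccc1
Why: This Williamson ether synthesis on the phenoxide masks the syringyl OH with a group that tolerates aryllithium formation, BF3·OEt2, fluoride, the cobalt catalyst and DDQ.

**Step 7**
Reactants: 17 2-(benzyloxy)-5-bromo-1,3-dimethoxybenzene; 15 (3S,4S,5R)-3,4-dimethyl-5-[(triisopropylsilyl)ethynyl]dihydrofuran-2(3H)-one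
Product: 19 (2R,3S,4S)-5-(4-benzyloxy-3,5-dimethoxyphenyl)-3,4-dimethyl-2-[(triisopropylsilyl)ethynyl]tetrahydrofuran-5-ol (anomeric mixture), via aryllithium 18 (not isolated)
Conditions: 17, n-BuLi, THF, −78 °C; then 15, −78 °C; aq NH4Cl
Reagents that add atoms: none
Why: Bromine–lithium exchange followed by 1,2-addition of the aryllithium to the lactone stops at the hemiketal because the tetrahedral lithium alkoxide persists at −78 °C, and the undefined anomeric centre is planarised in the next step.

**Step 8**
Reactants: 19 hemiketal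
Product: 21 (2R,3S,4S,5S)-5-(4-benzyloxy-3,5-dimethoxyphenyl)-3,4-dimethyl-2-[(triisopropylsilyl)ethynyl]tetrahydrofuran, via aryl oxocarbenium ion 20 (not isolated)
Conditions: Et3SiH, BF3·OEt2, CH2Cl2, −78 °C; aq NaHCO3
Reagents that add atoms: none
Why: In this reductive deoxygenation of a cyclic hemiketal (ionic hydrogenation) BF3·OEt2 generates the aryl-stabilised oxocarbenium ion 20, whose favoured envelope holds both methyls pseudoequatorial, and Et3SiH attacks its inside face, which is also the face away from the C3 methyl and the C2 alkynyl group, so the aryl group ends trans to the C4 methyl and C5 is set as S.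

**Step 9**
Reactants: 21 silyl alkyne
Product: 22 (2R,3S,4S,5S)-5-(4-benzyloxy-3,5-dimethoxyphenyl)-2-ethynyl-3,4-dimethyltetrahydrofuran
Conditions: Bu4NF, THF, 0 °C to rt
Reagents that add atoms: none
Why: Fluoride-mediated protodesilylation cleaves only the C(sp)–Si bond and leaves the ethers and the four ring stereocentres untouched.

**Step 10**
Reactants: 22 (2R,3S,4S,5S)-5-(4-benzyloxy-3,5-dimethoxyphenyl)-2-ethynyl-3,4-dimethyltetrahydrofuran; 23 2,3-dimethoxybuta-1,3-diene
Product: 24 (2R,3S,4S,5S)-5-(4-benzyloxy-3,5-dimethoxyphenyl)-2-(4,5-dimethoxycyclohexa-1,4-dien-1-yl)-3,4-dimethyltetrahydrofuran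
Conditions: CoBr2(dppe) (10 mol %), Zn (20 mol %), ZnI2 (20 mol %), 23 (2 equiv), dry CH2Cl2, rt; filtration through Et3N-deactivated silica
Reagents that add atoms: none
Why: Zn reduces CoBr2(dppe) to a monovalent cobalt species and ZnI2 abstracts bromide, so a cationic [Co(dppe)]+ fragment binds the s-cis diene 23 and the C2-ethynyl group of 22, and oxidative cyclisation to a trivalent cobaltacycle followed by reductive elimination forms the two C–C bonds between the diene termini and the two alkyne carbons. The closest known reaction type is the cobalt-catalysed neutral Diels–Alder reaction of terminal alkynes, propargylic ethers included, with 2,3-disubstituted and oxygen-substituted 1,3-dienes. The one ring closed is the six-membered carbocycle of ring A, formed in an intermolecular (4+2) mode at the 1,4-cyclohexadiene oxidation level. No stereocentre is created, and C2 to C5 are spectators. The step needs cross-cycloaddition to beat alkyne cyclotrimerisation, which excess diene, the dppe ligand and the non-coordinating solvent favour, and the twofold symmetry of 23 removes any regiochemical choice, so the methoxy groups can only end para and meta to C2. The step also needs intact ring stereocentres: catalytic ZnI2 is too weak to ionise the propargylic C2–O bond, and C5 already carries its aryl group trans to the C4 methyl, so a reversible opening there would be degenerate.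

**Step 11**
Reactants: 24 cyclohexadienyl tetrahydrofuran
Product: 25 (2R,3S,4S,5S)-5-(4-benzyloxy-3,5-dimethoxyphenyl)-2-(3,4-dimethoxyphenyl)-3,4-dimethyltetrahydrofuran
Conditions: DDQ (1.0 equiv), toluene, 0 °C; filtration through basic alumina
Reagents that add atoms: none
Why: In this dehydrogenative aromatisation DDQ abstracts hydride from a doubly allylic CH2 of the electron-rich bis(enol ether) diene much faster than from the benzylic ether C–H bonds at C2 and C5, so one equivalent at low temperature should be consumed by ring A alone.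

**Step 12**
Reactants: 25 benzyl ether
Product: 26 4-[(2S,3S,4S,5R)-5-(3,4-dimethoxyphenyl)-3,4-dimethyltetrahydrofuran-2-yl]-2,6-dimethoxyphenol, which is (2R,3S,4S,5S) in the numbering used here (target)
Conditions: H2 (1 atm), 10% Pd/C, EtOAc, rt, stopped after one equivalent of H2
Reagents that add atoms: none
Why: In this catalytic hydrogenolysis the primary O–CH2Ph bond is cleaved faster than the secondary, flanked benzylic C–O bonds of the tetrahydrofuran in a neutral solvent at atmospheric pressure, and no stereocentre is affected.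

**Compound list**
1 | (triisopropylsilyl)acetylene | C#C[Si](C(C)C)(C(C)C)C(C)C | starting material
2 | lithium (triisopropylsilyl)acetylide | [Li]C#C[Si](C(C)C)(C(C)C)C(C)C | intermediate
3 | 3-(triisopropylsilyl)prop-2-ynal | O=CC#C[Si](C(C)C)(C(C)C)C(C)C | intermediate
4 | (Z)-but-2-ene | C/C=C\C | starting material
5 | (+)-B-methoxydiisopinocampheylborane | COB([C@H]1C[C@H]2C[C@@H]([C@@H]1C)C2(C)C)[C@H]1C[C@H]2C[C@@H]([C@@H]1C)C2(C)C | starting material
6 | (Z)-crotylpotassium | [K+].[CH2-]/C=C\C | intermediate
7 | (Z)-crotyldiisopinocampheylborane | C/C=C\CB([C@H]1C[C@H]2C[C@@H]([C@@H]1C)C2(C)C)[C@H]1C[C@H]2C[C@@H]([C@@H]1C)C2(C)C | intermediate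
8 | (3R,4S)-4-methyl-1-(triisopropylsilyl)hex-5-en-1-yn-3-yl diisopinocampheylborinate | CC(C)[Si](C#C[C@H](OB([C@H]1C[C@H]2C[C@@H]([C@@H]1C)C2(C)C)[C@H]1C[C@H]2C[C@@H]([C@@H]1C)C2(C)C)[C@@H](C)C=C)(C(C)C)C(C)C | intermediate
9 | (3R,4S)-4-methyl-1-(triisopropylsilyl)hex-5-en-1-yn-3-ol | CC(C)[Si](C#C[C@H](O)[C@@H](C)C=C)(C(C)C)C(C)C | intermediate
10 | O,C-bis(9-borabicyclo[3.3.1]nonan-9-yl) adduct of 9 | CC(C)[Si](C#C[C@H](OB1C2CCCC1CCC2)[C@@H](C)CCB1C2CCCC1CCC2)(C(C)C)C(C)C | intermediate
11 | (3S,4R)-3-methyl-6-(triisopropylsilyl)hex-5-yne-1,4-diol | CC(C)[Si](C#C[C@H](O)[C@@H](C)CCO)(C(C)C)C(C)C | intermediate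
12 | (4S,5R)-4-methyl-5-[(triisopropylsilyl)ethynyl]tetrahydrofuran-2-ol | CC(C)[Si](C#C[C@@H]1OC(O)C[C@@H]1C)(C(C)C)C(C)C | intermediate
13 | (4S,5R)-4-methyl-5-[(triisopropylsilyl)ethynyl]dihydrofuran-2(3H)-one | CC(C)[Si](C#C[C@@H]1OC(=O)C[C@@H]1C)(C(C)C)C(C)C | intermediate
14 | lithium enolate of 13 | CC(C)[Si](C#C[C@@H]1OC(O[Li])=C[C@@H]1C)(C(C)C)C(C)C | intermediate
15 | (3S,4S,5R)-3,4-dimethyl-5-[(triisopropylsilyl)ethynyl]dihydrofuran-2(3H)-one | CC(C)[Si](C#C[C@@H]1OC(=O)[C@@H](C)[C@@H]1C)(C(C)C)C(C)C | intermediate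
16 | 4-bromo-2,6-dimethoxyphenol | COc1cc(Br)cc(OC)c1O | starting material
17 | 2-(benzyloxy)-5-bromo-1,3-dimethoxybenzene | COc1cc(Br)cc(OC)c1OCc1ccccc1 | intermediate
18 | 4-(benzyloxy)-3,5-dimethoxyphenyllithium | [Li]c1cc(OC)c(OCc2ccccc2)c(OC)c1 | intermediate
19 | (2R,3S,4S)-5-(4-benzyloxy-3,5-dimethoxyphenyl)-3,4-dimethyl-2-[(triisopropylsilyl)ethynyl]tetrahydrofuran-5-ol | CC(C)[Si](C#C[C@@H]1OC(O)(c2cc(OC)c(OCc3ccccc3)c(OC)c2)[C@@H](C)[C@@H]1C)(C(C)C)C(C)C | intermediate
20 | aryl oxocarbenium ion from 19 | CC(C)[Si](C#C[C@@H]1[O+]=C(c2cc(OC)c(OCc3ccccc3)c(OC)c2)[C@@H](C)[C@@H]1C)(C(C)C)C(C)C | intermediate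
21 | (2R,3S,4S,5S)-5-(4-benzyloxy-3,5-dimethoxyphenyl)-3,4-dimethyl-2-[(triisopropylsilyl)ethynyl]tetrahydrofuran | CC(C)[Si](C#C[C@@H]1O[C@H](c2cc(OC)c(OCc3ccccc3)c(OC)c2)[C@@H](C)[C@@H]1C)(C(C)C)C(C)C | intermediate
22 | (2R,3S,4S,5S)-5-(4-benzyloxy-3,5-dimethoxyphenyl)-2-ethynyl-3,4-dimethyltetrahydrofuran | C#C[C@@H]1O[C@H](c2cc(OC)c(OCc3ccccc3)c(OC)c2)[C@@H](C)[C@@H]1C | intermediate
23 | 2,3-dimethoxybuta-1,3-diene | COC(=C)C(=C)OC | starting material
24 | (2R,3S,4S,5S)-5-(4-benzyloxy-3,5-dimethoxyphenyl)-2-(4,5-dimethoxycyclohexa-1,4-dien-1-yl)-3,4-dimethyltetrahydrofuran | COC1=C(OC)CC(=CC1)[C@@H]2O[C@H](c3cc(OC)c(OCc4ccccc4)c(OC)c3)[C@@H](C)[C@@H]2C | intermediate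
25 | (2R,3S,4S,5S)-5-(4-benzyloxy-3,5-dimethoxyphenyl)-2-(3,4-dimethoxyphenyl)-3,4-dimethyltetrahydrofuran | COc1ccc([C@@H]2O[C@H](c3cc(OC)c(OCc4ccccc4)c(OC)c3)[C@@H](C)[C@@H]2C)cc1OC | intermediate
26 | 4-[(2S,3S,4S,5R)-5-(3,4-dimethoxyphenyl)-3,4-dimethyltetrahydrofuran-2-yl]-2,6-dimethoxyphenol | COc1ccc([C@@H]2O[C@H](c3cc(OC)c(O)c(OC)c3)[C@@H](C)[C@@H]2C)cc1OC | target

**Step count**
Total: 12 steps. Longest linear sequence: 11 steps (steps 1 to 5 and 7 to 12, from compound 1). Step 6 is a one-step side branch.

**Steps most likely to fail**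

Step 10 (key step). Cyclotrimerisation of the terminal alkyne may outrun the cross-cycloaddition. The α-branched alkyne may bind the metal slowly. ZnI2 together with traces of water may hydrolyse or oligomerise the electron-rich diene.
The fallback runs from 22 back to 25. It gives the alkyne a removable formyl activator, so the same two ring bonds form in a thermal normal-demand Diels–Alder reaction.
- Deprotonation of 22 (n-BuLi, THF, −78 °C) and quenching with DMF should give the tetrahydrofuranyl propynal F1.
- Warming F1 with 23 in toluene should give the 4,5-dimethoxycyclohexa-1,4-diene-1-carbaldehyde F2.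
- DDQ should aromatise F2 to the 4,5-dimethoxybenzaldehyde F3.
- A Tsuji–Wilkinson decarbonylation with catalytic [Rh(dppp)2]Cl in refluxing xylene removes the formyl group and rejoins the route at 25.

Step 8. Hydride delivery may show poor facial selectivity. Proton loss from the oxocarbenium ion may scramble C4. The benzylic C5–O bond may open with over-reduction.
The fallback runs from 19 back to 21 and replaces kinetic hydride delivery by a reversible ring closure.
- NaBH4 in MeOH reduces 19 through its open hydroxy ketone form to the alkynyl 1,4-diol F4. Both C5 carbinol epimers are usable.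
- Catalytic camphorsulfonic acid in CH2Cl2 at 0 °C ionises only the syringyl carbinol.
- The C2 hydroxyl group captures the benzylic cation. The C2–O bond is never broken, so C2 is retained.
- The closure is reversible, so the aryl group should settle trans to the C4 methyl, giving 21.

Step 11. Hydride abstraction may continue at the C2–H of the newly formed dimethoxybenzylic ether. The acidic hydroquinone by-product may epimerise the strained cis C2/C3 pair through ring opening.
The fallback runs from 24 directly to 26 and uses no quinone oxidant.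
- 10% Pd/C in EtOAc at 50 °C under argon dehydrogenates the cyclohexadiene, which acts as its own hydrogen donor, as 1,4-cyclohexadiene does in catalytic transfer hydrogenolysis of benzyl ethers.
- The hydrogen released is passed on to the benzyl ether.
- A final period under H2 (1 atm) at rt completes the debenzylation.
- This fallback makes no compound outside the list (F0).

**Further compounds**
F1 | step 10 | 3-[(2R,3S,4S,5S)-5-(4-benzyloxy-3,5-dimethoxyphenyl)-3,4-dimethyltetrahydrofuran-2-yl]prop-2-ynal | O=CC#C[C@@H]1O[C@H](c2cc(OC)c(OCc3ccccc3)c(OC)c2)[C@@H](C)[C@@H]1C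
F2 | step 10 | 2-[(2R,3S,4S,5S)-5-(4-benzyloxy-3,5-dimethoxyphenyl)-3,4-dimethyltetrahydrofuran-2-yl]-4,5-dimethoxycyclohexa-1,4-diene-1-carbaldehyde | O=CC1=C(CC(OC)=C(OC)C1)[C@@H]1O[C@H](c2cc(OC)c(OCc3ccccc3)c(OC)c2)[C@@H](C)[C@@H]1C
F3 | step 10 | 2-[(2R,3S,4S,5S)-5-(4-benzyloxy-3,5-dimethoxyphenyl)-3,4-dimethyltetrahydrofuran-2-yl]-4,5-dimethoxybenzaldehyde | O=Cc1cc(OC)c(OC)cc1[C@@H]1O[C@H](c2cc(OC)c(OCc3ccccc3)c(OC)c2)[C@@H](C)[C@@H]1C
F4 | step 8 | (1RS,2S,3S,4R)-1-(4-benzyloxy-3,5-dimethoxyphenyl)-2,3-dimethyl-6-(triisopropylsilyl)hex-5-yne-1,4-diol | CC(C)[Si](C#C[C@H](O)[C@@H](C)[C@H](C)C(O)c1cc(OC)c(OCc2ccccc2)c(OC)c1)(C(C)C)C(C)C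
F0 | step 11 | none | none
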